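**Retrosynthetic overview**

1. The target is unmasked last from its 2-(trimethylsilyl)ethyl ester / TBS ether by fluoride.
2. Key disconnection, in the only ring (O1, C2, C3=O, C4–OH, C5, C6H2): cut O1–C6 and C3–C4, and with them the exocyclic C5–CH2 bond. The ring is the enol of the oxa-Michael adduct of a 3-methylene-1,2-dione, which is the [3,3] product of a 1-acyl-1-(allyloxy)allene. That allene comes from fragment B (an α-lithiated allyl allenyl ether) and fragment A (a malic acid dioxolanone); the ring is formed in that one step.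
3. Enabling feature: the diosphenol C3(=O)–C4(OH)=C5 whose C5 carries a CH2–CH=CH arm and whose C6H2–O1 lies β to C4. The C4 enol oxygen is the former ether oxygen of the allyl allenyl ether, and O1 is the acetonide-masked hydroxyl of malic acid.
4. Fragment A: (S)-malic acid supplies C3, C2 (S), the side-chain CH2 and the methyl-bearing alkene carbon. The (E)-enoate is made by β-keto ester → (Z)-enol triflate → Negishi methylation.
5. Fragment B: ethyl (3S)-3-hydroxybutanoate, Fráter–Seebach methylation, vinyl addition, O-propargylation, isomerisation to the allenyl ether.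

Key step: step 12

Remark: the carbinol carbon that carries the propargyl and later the allenyl ether is used as an epimer mixture, because it becomes an sp2 carbon in the key step.

**Route**

Step 1
Reactants: 1 (S)-malic acid
Product: 2 2-[(4S)-2,2-dimethyl-5-oxo-1,3-dioxolan-4-yl]acetic acid
Conditions: 2,2-dimethoxypropane, p-TsOH·H2O (cat.), rt
Reagents that add atoms: 2,2-dimethoxypropane, COC(C)(C)OC
Why: Acid-catalysed transacetalisation should close the five-membered dioxolanone on the α-hydroxy acid terminus under thermodynamic control and leave the β-carboxyl free; the malic stereocentre is not touched.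

Step 2
Reactants: 3 ε-caprolactone; 4 2-(trimethylsilyl)ethanol
Product: 5 2-(trimethylsilyl)ethyl 6-hydroxyhexanoate
Conditions: 4 (4 equiv), NaH (cat.), THF, 0 °C → rt; AcOH quench
Reagents that add atoms: none
Why: Alkoxide-catalysed ring-opening transesterification of the lactone, with the excess alcohol keeping the hydroxy ester monomeric.

Step 3
Reactants: 2 dioxolanone acid; 6 Meldrum's acid; 5 2-(trimethylsilyl)ethyl 6-hydroxyhexanoate
Product: 8 2-(trimethylsilyl)ethyl 6-({4-[(4S)-2,2-dimethyl-5-oxo-1,3-dioxolan-4-yl]-3-oxobutanoyl}oxy)hexanoate, via acyl Meldrum's acid 7 (not isolated)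
Conditions: 6, DCC, DMAP, CH2Cl2, 0 °C → rt; filter, cold 0.5 M HCl wash; then 5, toluene, 80 °C
Reagents that add atoms: none
Why: Oikawa–Yonemitsu β-keto ester synthesis: carbodiimide C-acylation of Meldrum's acid, then thermal cycloreversion to an acylketene that the primary alcohol traps, under conditions that neither enolise nor open the dioxolanone.

Step 4
Reactants: 8 β-keto ester
Product: 9 2-(trimethylsilyl)ethyl 6-{[(2Z)-4-[(4S)-2,2-dimethyl-5-oxo-1,3-dioxolan-4-yl]-3-{[(trifluoromethyl)sulfonyl]oxy}but-2-enoyl]oxy}hexanoate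
Conditions: NaH (1.05 equiv), THF, 0 °C; PhNTf2, 0 °C → rt
Reagents that add atoms: N-phenylbis(trifluoromethanesulfonimide), O=S(=O)(N(c1ccccc1)S(=O)(=O)C(F)(F)F)C(F)(F)F
Why: O-Triflation of the chelated sodium enolate of the β-keto ester should give the (Z)-enol triflate (triflate cis to the ester); only the doubly activated CH2 is deprotonated, so the β-oxygen is not eliminated.

Step 5
Reactants: 9 (Z)-enol triflate
Product: 10 2-(trimethylsilyl)ethyl 6-{[(2E)-4-[(4S)-2,2-dimethyl-5-oxo-1,3-dioxolan-4-yl]-3-methylbut-2-enoyl]oxy}hexanoate (fragment A)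
Conditions: MeZnCl, Pd(PPh3)4 (cat.), THF, rt
Reagents that add atoms: methylzinc chloride, C[Zn]Cl
Why: Negishi cross-coupling of the enol triflate with retention of alkene geometry places the methyl cis to the ester, which is the (E)-enoate; the organozinc should not attack the dioxolanone or the esters.

Step 6
Reactants: 11 ethyl (3S)-3-hydroxybutanoate
Product: 12 ethyl (2S,3S)-3-hydroxy-2-methylbutanoate
Conditions: LiN(i-Pr)2 (commercial solution, 2.2 equiv), THF, −50 → −20 °C; MeI, HMPA, −78 → 0 °C; aq. NH4Cl
Reagents that add atoms: iodomethane, CI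
Why: Fráter–Seebach alkylation: the chelated alkoxide–enolate dianion is methylated anti to the C3 methyl group, so the (3S) carbinol sets the new (2S) centre.

Step 7
Reactants: 12 ethyl (2S,3S)-3-hydroxy-2-methylbutanoate
Product: 13 ethyl (2S,3S)-3-[(tert-butyldimethylsilyl)oxy]-2-methylbutanoate
Conditions: TBSCl, imidazole, DMF, rt
Reagents that add atoms: tert-butyldimethylsilyl chloride, CC(C)(C)[Si](C)(C)Cl
Why: Standard imidazole-promoted silylation of a secondary alcohol.

Step 8
Reactants: 13 silyl ether ester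
Product: 14 (2S,3S)-3-[(tert-butyldimethylsilyl)oxy]-2-methylbutanal
Conditions: i-Bu2AlH (1.05 equiv), CH2Cl2, −78 °C; MeOH, aq. KNaC4H4O6
Reagents that add atoms: none
Why: Partial reduction of the ester: the aluminium hemiacetal should survive at −78 °C until work-up, and the non-basic conditions should leave the α-stereocentre intact.

Step 9
Reactants: 14 aldehyde
Product: 15 (4R,5S)-5-[(tert-butyldimethylsilyl)oxy]-4-methylhex-1-en-3-ol (mixture of C3 epimers)
Conditions: CH2=CHMgBr, THF, −78 → 0 °C; aq. NH4Cl
Reagents that add atoms: vinylmagnesium bromide, C=C[Mg]Br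
Why: Grignard addition to the aldehyde; the new carbinol centre forms as a Felkin/anti-Felkin mixture, which does not matter because this carbon becomes sp2 in step 12.

Step 10
Reactants: 15 allylic alcohol
Product: 16 tert-butyldimethyl{[(2S,3R)-3-methyl-4-(prop-2-yn-1-yloxy)hex-5-en-2-yl]oxy}silane (mixture of C4 epimers)
Conditions: NaH, propargyl bromide, Bu4NI (cat.), THF, 0 °C → rt
Reagents that add atoms: propargyl bromide, C#CCBr
Why: Williamson etherification of the sodium alkoxide with the reactive propargylic bromide, run cold so that alkylation should outpace silyl migration.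

Step 11
Reactants: 16 propargyl ether
Product: 17 tert-butyldimethyl{[(2S,3R)-3-methyl-4-(propa-1,2-dien-1-yloxy)hex-5-en-2-yl]oxy}silane (fragment B; mixture of C4 epimers)
Conditions: KOt-Bu (0.3 equiv), THF, 0 °C → rt
Reagents that add atoms: none
Why: Base-catalysed propargyl-to-allenyl ether isomerisation (prototropic shift), which should stop at the alkoxyallene at room temperature, below the temperature of its own Claisen rearrangement.

Step 12
Reactants: 17 allenyl ether (fragment B); 10 dioxolanone enoate (fragment A)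
Product: 22 2-(trimethylsilyl)ethyl 6-{[(2E)-4-[(2S)-5-[(2E,4R,5S)-5-[(tert-butyldimethylsilyl)oxy]-4-methylhex-2-en-1-yl]-4-hydroxy-3-oxo-3,6-dihydro-2H-pyran-2-yl]-3-methylbut-2-enoyl]oxy}hexanoate, via lithioallene 18 (not isolated), via tetrahedral lithium alkoxide 19 (not isolated), via hydroxy allenyl ketone 20 (not isolated), via methylene diketone 21 (not isolated)
Conditions: 17, n-BuLi (1.05 equiv), THF, −78 °C; add 10, −78 °C; AcOH (1.1 equiv), −78 °C → rt; dilute with toluene, 70 °C
Reagents that add atoms: none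
Why: Proposed new method: α-lithiation of the alkoxyallene and addition to the activated lactone carbonyl of 10 forms the C3–C4 bond and a tetrahedral lithium alkoxide that should not collapse at −78 °C (so no second addition); buffered protonation releases acetone and the C2 hydroxyl, heating triggers the [3,3] shift of the allyl allenyl ether (O–C bond broken, C5–CH2 bond made, C4 becomes a ketone), and the C2 hydroxyl then adds to C6 of the resulting 3-methylene-1,2-dione to give the C4=C5 enol directly. The closest known reaction types are the acylation of 1-lithio-1-alkoxyallenes by amides and lactones, the Claisen rearrangement of allyl allenyl ethers to 2-methylene-4-enals and the rearrangement of 2-acyl allyl vinyl ethers to α-dicarbonyls, which have not been combined as this domino on a 1-acyl-1-(allyloxy)allene. The one ring closes by 6-endo-trig oxa-Michael addition, the only cyclisation open to the hydroxyl once the allene has been consumed. No stereocentre is created: C2 comes unchanged from malic acid, the two side-chain centres come from 17, and the (E)-alkene should follow from a chair transition state in which the branched substituent is equatorial, since it would clash with the acyl group on C4 if axial. The step needs attack at the dioxolanone carbonyl ahead of enolisation or attack at the hindered enoate and the remote ester (it is the most electrophilic carbonyl, and addition is run at −78 °C), and it needs the sigmatropic shift to precede addition of the hydroxyl to the central allene carbon, which the absence of base after the acetic acid quench and the donor oxygen on the allene should secure.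

Step 13
Reactants: 22 silyl-protected diosphenol
Product: 23 6-{[(2E)-4-[(2S)-4-hydroxy-5-[(2E,4R,5S)-5-hydroxy-4-methylhex-2-en-1-yl]-3-oxo-3,6-dihydro-2H-pyran-2-yl]-3-methylbut-2-enoyl]oxy}hexanoic acid (6,7-diketothiomarinolic acid C6)
Conditions: Bu4NF (4 equiv), degassed THF, 0 °C → rt; AcOH quench, 0 °C
Reagents that add atoms: none
Why: Fluoride-mediated desilylation cleaves the TBS ether and fragments the 2-(trimethylsilyl)ethyl ester to ethene and the carboxylate; the diosphenol should sit as its enolate, which resists further deprotonation at C2, until the acidic quench.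

**Compound list**

1 | (S)-malic acid | O=C(O)C[C@H](O)C(=O)O | starting material
2 | 2-[(4S)-2,2-dimethyl-5-oxo-1,3-dioxolan-4-yl]acetic acid | OC(=O)C[C@@H]1OC(C)(C)OC1=O | intermediate
3 | ε-caprolactone (oxepan-2-one) | O=C1CCCCCO1 | starting material
4 | 2-(trimethylsilyl)ethanol | C[Si](C)(C)CCO | starting material
5 | 2-(trimethylsilyl)ethyl 6-hydroxyhexanoate | OCCCCCC(=O)OCC[Si](C)(C)C | intermediate
6 | Meldrum's acid (2,2-dimethyl-1,3-dioxane-4,6-dione) | CC1(C)OC(=O)CC(=O)O1 | starting material
7 | 5-{[(4S)-2,2-dimethyl-5-oxo-1,3-dioxolan-4-yl]acetyl}-2,2-dimethyl-1,3-dioxane-4,6-dione (acyl Meldrum's acid, drawn as keto tautomer) | CC1(C)OC(=O)C(C(=O)C[C@@H]2OC(C)(C)OC2=O)C(=O)O1 | intermediate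
8 | 2-(trimethylsilyl)ethyl 6-({4-[(4S)-2,2-dimethyl-5-oxo-1,3-dioxolan-4-yl]-3-oxobutanoyl}oxy)hexanoate | O=C(C[C@@H]1OC(C)(C)OC1=O)CC(=O)OCCCCCC(=O)OCC[Si](C)(C)C | intermediate
9 | 2-(trimethylsilyl)ethyl 6-{[(2Z)-4-[(4S)-2,2-dimethyl-5-oxo-1,3-dioxolan-4-yl]-3-{[(trifluoromethyl)sulfonyl]oxy}but-2-enoyl]oxy}hexanoate | FC(F)(F)S(=O)(=O)O/C(=C\C(=O)OCCCCCC(=O)OCC[Si](C)(C)C)C[C@@H]1OC(C)(C)OC1=O | intermediate
10 | 2-(trimethylsilyl)ethyl 6-{[(2E)-4-[(4S)-2,2-dimethyl-5-oxo-1,3-dioxolan-4-yl]-3-methylbut-2-enoyl]oxy}hexanoate | C/C(=C\C(=O)OCCCCCC(=O)OCC[Si](C)(C)C)C[C@@H]1OC(C)(C)OC1=O | intermediate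
11 | ethyl (3S)-3-hydroxybutanoate | CCOC(=O)C[C@H](C)O | starting material
12 | ethyl (2S,3S)-3-hydroxy-2-methylbutanoate | CCOC(=O)[C@@H](C)[C@H](C)O | intermediate
13 | ethyl (2S,3S)-3-[(tert-butyldimethylsilyl)oxy]-2-methylbutanoate | CCOC(=O)[C@@H](C)[C@H](C)O[Si](C)(C)C(C)(C)C | intermediate
14 | (2S,3S)-3-[(tert-butyldimethylsilyl)oxy]-2-methylbutanal | O=C[C@@H](C)[C@H](C)O[Si](C)(C)C(C)(C)C | intermediate
15 | (4R,5S)-5-[(tert-butyldimethylsilyl)oxy]-4-methylhex-1-en-3-ol (C3 epimers) | C=CC(O)[C@@H](C)[C@H](C)O[Si](C)(C)C(C)(C)C | intermediate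
16 | tert-butyldimethyl{[(2S,3R)-3-methyl-4-(prop-2-yn-1-yloxy)hex-5-en-2-yl]oxy}silane (C4 epimers) | C#CCOC(C=C)[C@@H](C)[C@H](C)O[Si](C)(C)C(C)(C)C | intermediate
17 | tert-butyldimethyl{[(2S,3R)-3-methyl-4-(propa-1,2-dien-1-yloxy)hex-5-en-2-yl]oxy}silane (C4 epimers) | C=C=COC(C=C)[C@@H](C)[C@H](C)O[Si](C)(C)C(C)(C)C | intermediate
18 | 1-lithio derivative of 17 (lithium on the oxygen-bearing allene carbon) | C=C=C([Li])OC(C=C)[C@@H](C)[C@H](C)O[Si](C)(C)C(C)(C)C | intermediate
19 | tetrahedral adduct of 18 at the lactone carbonyl of 10 (lithium 4-allenyl-2,2-dimethyl-1,3-dioxolan-4-olate) | C/C(=C\C(=O)OCCCCCC(=O)OCC[Si](C)(C)C)C[C@@H]1OC(C)(C)OC1(O[Li])C(=C=C)OC(C=C)[C@@H](C)[C@H](C)O[Si](C)(C)C(C)(C)C | intermediate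
20 | 2-(trimethylsilyl)ethyl 6-{[(2E,5S)-7-{[(4R,5S)-5-[(tert-butyldimethylsilyl)oxy]-4-methylhex-1-en-3-yl]oxy}-5-hydroxy-3-methyl-6-oxonona-2,7,8-trienoyl]oxy}hexanoate | C/C(=C\C(=O)OCCCCCC(=O)OCC[Si](C)(C)C)C[C@H](O)C(=O)C(=C=C)OC(C=C)[C@@H](C)[C@H](C)O[Si](C)(C)C(C)(C)C | intermediate
21 | 2-(trimethylsilyl)ethyl 6-{[(2E,5S,10E,12R,13S)-13-[(tert-butyldimethylsilyl)oxy]-5-hydroxy-3,12-dimethyl-8-methylidene-6,7-dioxotetradeca-2,10-dienoyl]oxy}hexanoate | C/C(=C\C(=O)OCCCCCC(=O)OCC[Si](C)(C)C)C[C@H](O)C(=O)C(=O)C(=C)C/C=C/[C@@H](C)[C@H](C)O[Si](C)(C)C(C)(C)C | intermediate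
22 | 2-(trimethylsilyl)ethyl 6-{[(2E)-4-[(2S)-5-[(2E,4R,5S)-5-[(tert-butyldimethylsilyl)oxy]-4-methylhex-2-en-1-yl]-4-hydroxy-3-oxo-3,6-dihydro-2H-pyran-2-yl]-3-methylbut-2-enoyl]oxy}hexanoate | C/C(=C\C(=O)OCCCCCC(=O)OCC[Si](C)(C)C)C[C@@H]1OCC(C/C=C/[C@@H](C)[C@H](C)O[Si](C)(C)C(C)(C)C)=C(O)C1=O | intermediate
23 | 6-{[(2E)-4-[(2S)-4-hydroxy-5-[(2E,4R,5S)-5-hydroxy-4-methylhex-2-en-1-yl]-3-oxo-3,6-dihydro-2H-pyran-2-yl]-3-methylbut-2-enoyl]oxy}hexanoic acid | C/C(=C\C(=O)OCCCCCC(=O)O)C[C@@H]1OCC(C/C=C/[C@@H](C)[C@H](C)O)=C(O)C1=O | target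

**Step count and risks**

Total: 13 steps. Longest linear sequence: 8 steps (steps 6 to 13, from ethyl (3S)-3-hydroxybutanoate).

Steps most likely to fail:

1. Step 12. The freed hydroxyl may add to the central allene carbon (five-membered furanone) before the sigmatropic shift. The lithioallene may also act as a base toward 10 (enolisation with loss of C2 configuration, or ring opening by vinylogous elimination) instead of adding, and the lithiated allyl ether may undergo a Wittig-type rearrangement. The fallback runs known reactions stepwise with O1 masked and sets out from 10. Opening of the dioxolanone with MeNHOMe·HCl/i-PrMgCl (THF, −20 °C) should give, with loss of acetone, the α-hydroxy Weinreb amide F1. TESCl/imidazole should give its triethylsilyl ether F2. Acylation of lithioallene 18 (from 17 and n-BuLi) by F2 at −78 °C should give the isolable silyloxy allenyl ketone F3. Heating F3 in toluene should effect the allyl allenyl ether Claisen rearrangement to the silyloxy methylene diketone F4. Buffered HF·pyridine should remove only the triethylsilyl group to give 21, which should close by oxa-Michael addition, so the route is rejoined at 22.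

2. Step 13. During the long exposure to basic fluoride that the ester needs, the diosphenolate may shuffle protons through the 3,4-diketone to the C2=C3 enol (loss of the C2 stereocentre). It may also open by retro-oxa-Michael reaction or be oxidised by air. The fallback is an acid-only, two-stage unmasking that sets out from 22. Buffered HF·pyridine in THF/pyridine should cleave the TBS ether to the hydroxy 2-(trimethylsilyl)ethyl ester F5. TFA in CH2Cl2 at 0 °C should then cleave the ester by acidolysis, arriving at 23.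

3. Step 10. The silyl group may migrate from O5 to the new sodium alkoxide at O3 before alkylation, which would put the ether on the wrong oxygen, and the base may consume propargyl bromide by elimination. The fallback sets out from 15 and avoids any alkoxide: acid-catalysed etherification with propargyl 2,2,2-trichloroacetimidate (TfOH cat., CH2Cl2/cyclohexane, 0 °C) should give 16 directly, where the route is rejoined.

**Further compounds**

F1 | step 12 | 2-(trimethylsilyl)ethyl 6-{[(2E,5S)-5-hydroxy-6-[methoxy(methyl)amino]-3-methyl-6-oxohex-2-enoyl]oxy}hexanoate | C/C(=C\C(=O)OCCCCCC(=O)OCC[Si](C)(C)C)C[C@H](O)C(=O)N(C)OC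
F2 | step 12 | 2-(trimethylsilyl)ethyl 6-{[(2E,5S)-6-[methoxy(methyl)amino]-3-methyl-6-oxo-5-[(triethylsilyl)oxy]hex-2-enoyl]oxy}hexanoate | C/C(=C\C(=O)OCCCCCC(=O)OCC[Si](C)(C)C)C[C@H](O[Si](CC)(CC)CC)C(=O)N(C)OC
F3 | step 12 | triethylsilyl ether of 20 at the C5 hydroxyl (silyloxy allenyl ketone) | C/C(=C\C(=O)OCCCCCC(=O)OCC[Si](C)(C)C)C[C@H](O[Si](CC)(CC)CC)C(=O)C(=C=C)OC(C=C)[C@@H](C)[C@H](C)O[Si](C)(C)C(C)(C)C
F4 | step 12 | triethylsilyl ether of 21 at the C5 hydroxyl (silyloxy methylene diketone) | C/C(=C\C(=O)OCCCCCC(=O)OCC[Si](C)(C)C)C[C@H](O[Si](CC)(CC)CC)C(=O)C(=O)C(=C)C/C=C/[C@@H](C)[C@H](C)O[Si](C)(C)C(C)(C)C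
F5 | step 13 | 2-(trimethylsilyl)ethyl 6-{[(2E)-4-[(2S)-4-hydroxy-5-[(2E,4R,5S)-5-hydroxy-4-methylhex-2-en-1-yl]-3-oxo-3,6-dihydro-2H-pyran-2-yl]-3-methylbut-2-enoyl]oxy}hexanoate | C/C(=C\C(=O)OCCCCCC(=O)OCC[Si](C)(C)C)C[C@@H]1OCC(C/C=C/[C@@H](C)[C@H](C)O)=C(O)C1=O
F0 | step 10 | none | none
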